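Remark on the chemistry: all aryl oxygens are carried as benzyl ethers instead of methyl ethers, so that the last step is a neutral hydrogenolysis and no Lewis acid meets the acid-labile hydroxybenzyl–resorcinol links. 4-(Benzyloxy)benzaldehyde, 3-(benzyloxy)benzyl chloride, LiN(iPr)2 solution and Dess–Martin periodinane are taken as purchased.

## Structural features

Shanciguol is an achiral pentaphenol, 4,6-bis(4-hydroxybenzyl)-5-[2-(3-hydroxyphenyl)ethyl]benzene-1,3-diol, in which a resorcinol ring A is joined at C1 by a two-carbon bridge to a 3-hydroxyphenyl ring (a bibenzyl) and at C2 and C6 by single methylene groups to two 4-hydroxyphenyl rings. Ring A is pentasubstituted: only C4 bears hydrogen, and the three carbon substituents sit on the contiguous carbons C6, C1 and C2, each benzyl group lying between the bridge and a hydroxyl (C3 or C5). There is no stereocentre and no ring fusion, so no relation between neighbouring centres has to be set; a mirror plane through C1 and C4 makes C2/C6 and C3/C5 equivalent. The fragile elements are the five free phenols (air oxidation of electron-rich ring A) and, above all, the two diarylmethane links. C2 and C6 are ortho and para to the ring-A hydroxyls and carry a 4-hydroxybenzyl group, so ipso protonation can expel a quinone-methide-like benzyl cation; strong Brønsted or Lewis acids should therefore be kept away from the late intermediates. The real difficulty is the regiocontrolled assembly of the crowded pattern of three adjacent carbon substituents flanked by two oxygens, which direct benzylation of a preformed bibenzyl would not deliver cleanly because C4 competes. The key step exploits the symmetry: C2–C3–C4–C5–C6 with both benzylic carbons and their aryl rings is a 1,7-diarylheptane-3,5-dione in which C3 and C5 already stand at the carbonyl level of the future hydroxyls, so that only C1 is missing; it is brought in as the keto-level carbon of an oxalate whose second carbon becomes the first carbon of the bridge.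

## Logic of the disconnections

16 to 15. The five O–CH2Ph bonds are cut and the bridge is desaturated to a C=C bond. The reason is to unmask all phenols and to saturate the bridge in one neutral operation, so that the acid-labile links at C2 and C6 never meet a Lewis acid. The gain is a robust, non-polar penultimate compound. The demand on the forward step is that hydrogen over Pd/C reduces a hindered olefin and cleaves five aryl benzyl ethers without touching the diarylmethane C–C bonds.

15 to 11 and 14 (14 from 13, 13 from 12). The C=C bond between the two bridge carbons is cut. It is the only link between ring A and the 3-oxygenated ring, and an olefination makes it by carbonyl chemistry, free of the homocoupling that threatens a benzyl–benzyl alkylation. The gain is that the third aryl ring is split off as a one-step phosphorus reagent, while 11 holds every substituent of ring A. The demand is that 14 adds to a formyl group flanked by two benzyl groups; olefin geometry is irrelevant. The P–C bond of 13 leads back to 12.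

11 to 8 by way of 10 and 9. No skeletal bond is cut. The formyl group is traced to the ester through the primary alcohol, and the two ring-A benzyl ethers to the free phenols. The reason is that the annulation delivers C1 bearing an ester and two free hydroxyls. The demands are that hydride reaches an ester shielded by two ortho substituents and that the phenols are alkylated on oxygen.

8 to 4 and 5. The bonds C1–C2 and C1–C6 of ring A are cut. C1 is the only ring carbon that the symmetric diketone lacks, and 5 supplies it at ketone level, so aromatisation needs only loss of water, not an oxidation; the second carbon of 5 stays as the handle for the bridge. The gain is large: a pentasubstituted arene comes from an acyclic, symmetric precursor with both benzyl groups in place and no regiochemical choice. The demands are three: acylation at a terminal and not the central carbon of 4 (giving 6), closure through carbon and not oxygen, and aldol addition of C6 to the C1 ketone (giving 7) in preference to a Claisen closure of C4 on the ester carbonyl.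

4 to 1 and 2 by way of 3. The two saturated C–C bonds next to the aryl rings are traced to C=C bonds, and these are cut by a double aldol condensation that joins two molecules of 1 to one of 2. The reason is that 2 supplies C2 to C6 with the right oxidation pattern and 1 supplies each benzylic carbon with its ring. The demands are that condensation occurs at the methyl groups and not at the central carbon of 2, and that the hydrogenation of 3 spares the benzyl ethers.

## Other disconnections considered

Alternative 1: The cut runs through C1–C6 and C4–C5 of ring A. One piece is dimethyl 2-(4-methoxybenzyl)malonate A1 (C5, C6 and the C6 benzyl group); the other is (E)-3-(4-methoxybenzyl)-6-(3-methoxyphenyl)hex-3-en-2-one A2 (C1 with the complete arylethyl chain, C2 with its benzyl group, C3 and C4). In the forward sense NaOMe in methanol would add the anion of A1 to the β-carbon of A2, and the methyl ketone enolate would then close the ring on a malonate ester. The product would be methyl 1,3-bis(4-methoxybenzyl)-2-[2-(3-methoxyphenyl)ethyl]-4,6-dioxocyclohexane-1-carboxylate A3 as a diastereomer mixture.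
- In its favour: all three carbon substituents of ring A, the arylethyl chain included, arrive in the annulation, and the diastereomers do not matter.
- Against it here: the Michael step must join a fully substituted malonate carbon to the β-carbon of an α-branched enone, a crowded and reversible bond formation. A3 also stands one oxidation level below the arene and carries a surplus ester on a quaternary carbon, so ester removal and a dehydrogenation of a trisubstituted cyclohexane-1,3-dione must follow. A2 needs a regiocontrolled crossed aldol of its own.
- Structure: the alternative ignores the mirror symmetry and needs two different fragments, where the chosen plan builds ring A from one symmetric chain.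
- Mechanism: both are base-mediated polar annulations, but 8 is reached at the aromatic level by dehydration alone, whereas A3 needs an oxidant.
- Step economy: after ring formation the alternative is the better plan, since no carbon–carbon bond remains to be made at C1, against four operations from 8 to 15. Before and during aromatisation it is the worse plan, and the totals should be similar or slightly longer for the alternative.

Alternative 2: The cut lies outside ring A, at both CH2–aryl bonds of the benzyl groups. In the forward sense [4,6-dimethoxy-2-[2-(3-methoxyphenyl)ethyl]-1,3-phenylene]bis(methylene) dimethyl biscarbonate A4 would couple twice with 4-methoxyphenylboronic acid A5. The catalyst would be [Pd(C3H5)Cl]2 with 1,5-bis(diphenylphosphino)pentane, working through zerovalent palladium and benzylpalladium intermediates, and the product would be the pentamethyl ether of the target A6.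
- In its favour: ring A is bought and not built, the same mirror symmetry is used two-directionally (on this point the alternative is the equal of the chosen plan), and no mode of ring closure has to be controlled (on this point it is the better plan). The aryl groups are also introduced late and could be varied.
- Against it here: A4 must be made from 3,3′,5-trimethoxybibenzyl A7 by placing two one-carbon groups at C2 and C6. That double electrophilic substitution has to avoid C4 and the second anisole ring, the second substitution meets a deactivated and crowded ring, and reduction and carbonate formation follow. Each benzylic carbonate is flanked by the arylethyl chain and a methoxy group, so two hindered oxidative additions are needed. A6 as drawn would need five Lewis-acid ether cleavages on the acid-labile skeleton, though benzyl ethers could be substituted here as well.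
- Structure: equal use of symmetry, but the problem of the substitution pattern is moved to arene functionalisation, where C4 competes.
- Mechanism: catalytic cross-coupling is more predictable than a polyketone cyclisation.
- Step economy: the key step is short, but the way to A4 is judged longer than the three steps to 8.

Alternative 3: The cut removes C3–C4 and C5–C6 and re-forms C2–C3. Ring A comes from the four-carbon unit of 2,4-bis(4-methoxybenzyl)-3-[2-(3-methoxyphenyl)ethyl]cyclobut-2-en-1-one A8 and the two carbons of ethoxyacetylene A9. On heating, A8 would open, its ketene unit would add across the triple bond of A9 in a [2+2] sense, and a second ring opening with six-electron electrocyclisation and tautomerisation would give 5-ethoxy-2,4-bis(4-methoxybenzyl)-3-[2-(3-methoxyphenyl)ethyl]phenol A10.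
- In its favour: the pericyclic cascade is regiospecific, needs no acid or base, and places all three carbon chains and both oxygens in one thermal step. On predictability of the ring-forming mechanism, and on having the C1 chain in place, it is the better plan.
- Against it here: A8 is the hard part. A cyclobutenone that carries carbon substituents at all three remaining ring positions and an enolisable C4–H would need a regiocontrolled [2+2] of a monoalkylketene with an unsymmetrical dialkylalkyne, where ketene dimerisation and poor regioselectivity are to be expected. A10 has differentiated oxygens (OH and OEt), a distinction that a symmetric resorcinol does not need and that costs an extra ether cleavage.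
- Structure: the symmetry is left unused, which would be a strength for unsymmetrical congeners but brings nothing for this target.
- Mechanism: cleaner than the polar cascade of the chosen plan.
- Step economy: equal or better from the annulation onwards, but clearly worse before it, so the chosen plan should be shorter overall.

Key step: step 3

## Route

Step 1
Reactants: 1 4-(benzyloxy)benzaldehyde (two equivalents); 2 acetylacetone (pentane-2,4-dione)
Product: 3 (1E,6E)-1,7-bis[4-(benzyloxy)phenyl]hepta-1,6-diene-3,5-dione
Conditions: 2, B2O3 (0.7 equiv), EtOAc, 70 °C; then 1 (2 equiv), B(OnBu)3 (2 equiv), n-BuNH2 (cat.), 70 °C; then 0.4 M HCl, 60 °C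
Reagents that add atoms: 4-(benzyloxy)benzaldehyde (the second equivalent of 1), O=Cc1ccc(OCc2ccccc2)cc1
Why: Boron-templated double aldol condensation in which two molecules of 1 condense with one molecule of 2, one at each methyl group; chelation of the enol of 2 to boron (a templating complex of no single composition) blocks the central carbon against Knoevenagel reaction, B(OnBu)3 takes up the water, dilute acid releases 3, and the E,E geometry is the thermodynamic one.

Step 2
Reactants: 3 (1E,6E)-1,7-bis[4-(benzyloxy)phenyl]hepta-1,6-diene-3,5-dione
Product: 4 1,7-bis[4-(benzyloxy)phenyl]heptane-3,5-dione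
Conditions: H2 (1 atm), 10% Pd/C, Ph2S (cat.), THF–EtOAc, rt
Reagents that add atoms: none
Why: Catalytic hydrogenation of the two enone C=C bonds; Pd/C poisoned with diphenyl sulfide is an established means of saturating olefins while O-benzyl groups and ketones are left untouched.

Step 3
Reactants: 4 1,7-bis[4-(benzyloxy)phenyl]heptane-3,5-dione; 5 diethyl oxalate
Product: 8 ethyl 2,6-bis[4-(benzyloxy)benzyl]-3,5-dihydroxybenzoate, via triketo ester 6 (not isolated), via cyclic aldol 7 (not isolated)
Conditions: LiN(iPr)2 (2.2 equiv), THF, −78 → 0 °C; then into 5 (1.3 equiv), THF, −78 °C; AcOH, −78 °C → rt; then Et3N, EtOH, 50 °C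
Reagents that add atoms: none
Why: With ring-A numbering (identical to the heptane numbering of 4 for C2 to C6), two equivalents of LiN(iPr)2 convert 4 into its 2,4-dianion, whose terminal carbanion C2, the most basic and most nucleophilic site, attacks one ester carbonyl of 5 to form C1–C2; the oxalate adduct is long-lived at −78 °C, which should hold back a second addition, and the acetic acid quench releases 6. Triethylamine in ethanol then lets the enol(ate) of the C5 ketone add through C6 to the C1 keto carbonyl, a 6-(enolendo)-exo-trig aldol closure that forms C1–C6 and gives 7; E1cB loss of the C1 hydroxyl and enolisation of the two ketones aromatise ring A to 8. The closest established reaction types are the Claisen acylation of β-diketone dianions at the terminal carbon and the base-mediated aldol aromatisation of 2,4,6-triketones to resorcinols, the laboratory counterpart of the tetraketide cyclisation in bibenzyl biosynthesis. The stereocentres of 7 are transient and are erased on aromatisation, so no stereocontrol is required. Terminal instead of central acylation is secured by the dianion, and the symmetry of 4 makes the two termini equivalent, so both benzyl groups reach C2 and C6 without a regiochemical choice. Carbon instead of oxygen closure (no 4-pyrone) is secured by keeping the medium basic and never strongly acidic. A further competitor to be held back is the Claisen closure of the central carbon C4 on the ester carbonyl to a five-membered acylcyclopentanetrione; the much higher electrophilicity of the α-keto carbonyl, a weak amine base at moderate temperature in place of hot alkoxide, and the irreversibility of aromatisation should favour the aldol path. Because the ester side of C1 carries no hydrogen, C6 is the only carbon that can reach C1 through a six-membered transition state.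

Step 4
Reactants: 8 ethyl 2,6-bis[4-(benzyloxy)benzyl]-3,5-dihydroxybenzoate
Product: 9 ethyl 3,5-bis(benzyloxy)-2,6-bis[4-(benzyloxy)benzyl]benzoate
Conditions: BnBr (2.4 equiv), K2CO3, DMF, 50 °C
Reagents that add atoms: benzyl bromide (two equivalents are incorporated), BrCc1ccccc1
Why: Williamson ether synthesis; the two phenoxides alkylate on oxygen in a dipolar aprotic solvent, and the ester, shielded by two ortho benzyl groups, is inert to carbonate.

Step 5
Reactants: 9 ethyl 3,5-bis(benzyloxy)-2,6-bis[4-(benzyloxy)benzyl]benzoate
Product: 10 {3,5-bis(benzyloxy)-2,6-bis[4-(benzyloxy)benzyl]phenyl}methanol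
Conditions: LiAlH4, THF, 0 °C → reflux; aq. NaOH work-up
Reagents that add atoms: none
Why: Hydride reduction of an ester to the primary alcohol; di-ortho-substituted benzoates resist hydrolysis but are still reduced by the small AlH4− ion in refluxing THF, and benzyl ethers are inert.

Step 6
Reactants: 10 {3,5-bis(benzyloxy)-2,6-bis[4-(benzyloxy)benzyl]phenyl}methanol
Product: 11 3,5-bis(benzyloxy)-2,6-bis[4-(benzyloxy)benzyl]benzaldehyde
Conditions: Dess–Martin periodinane, CH2Cl2, 0 °C → rt
Reagents that add atoms: none
Why: Dess–Martin oxidation of a primary benzylic alcohol stops at the aldehyde and is mild enough for the electron-rich diarylmethane units.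

Step 7
Reactants: 12 3-(benzyloxy)benzyl chloride
Product: 13 [3-(benzyloxy)benzyl]triphenylphosphonium chloride
Conditions: PPh3, toluene, reflux
Reagents that add atoms: triphenylphosphine, c1ccc(cc1)P(c1ccccc1)c1ccccc1
Why: SN2 quaternisation of triphenylphosphine by a benzylic chloride; the salt should precipitate from toluene.

Step 8
Reactants: 11 3,5-bis(benzyloxy)-2,6-bis[4-(benzyloxy)benzyl]benzaldehyde; 13 [3-(benzyloxy)benzyl]triphenylphosphonium chloride
Product: 15 1,5-bis(benzyloxy)-2,4-bis[4-(benzyloxy)benzyl]-3-{2-[3-(benzyloxy)phenyl]ethenyl}benzene (E/Z mixture), via ylide 14 (not isolated)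
Conditions: 13, KOtBu, THF, 0 °C; then 11, 0 °C → reflux
Reagents that add atoms: none
Why: Wittig olefination with a semi-stabilised benzylic ylide, a reaction type that tolerates di-ortho-substituted benzaldehydes; the E/Z mixture is of no consequence because the olefin is saturated in the next step.

Step 9
Reactants: 15 1,5-bis(benzyloxy)-2,4-bis[4-(benzyloxy)benzyl]-3-{2-[3-(benzyloxy)phenyl]ethenyl}benzene
Product: 16 shanciguol, 4,6-bis(4-hydroxybenzyl)-5-[2-(3-hydroxyphenyl)ethyl]benzene-1,3-diol
Conditions: H2 (3 atm), 10% Pd/C, THF–MeOH, rt
Reagents that add atoms: none
Why: Catalytic hydrogenation saturates the stilbene C=C bond and hydrogenolyses the five aryl benzyl ethers in one neutral operation; diarylmethane and bibenzyl C–C bonds are inert under these conditions, and no stereocentre is formed.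

## Compound list

1 | 4-(benzyloxy)benzaldehyde | O=Cc1ccc(OCc2ccccc2)cc1 | starting material
2 | acetylacetone (pentane-2,4-dione) | CC(=O)CC(C)=O | starting material
3 | (1E,6E)-1,7-bis[4-(benzyloxy)phenyl]hepta-1,6-diene-3,5-dione (drawn as the diketo tautomer) | O=C(/C=C/c1ccc(OCc2ccccc2)cc1)CC(=O)/C=C/c1ccc(OCc2ccccc2)cc1 | intermediate
4 | 1,7-bis[4-(benzyloxy)phenyl]heptane-3,5-dione | O=C(CCc1ccc(OCc2ccccc2)cc1)CC(=O)CCc1ccc(OCc2ccccc2)cc1 | intermediate
5 | diethyl oxalate | CCOC(=O)C(=O)OCC | starting material
6 | ethyl 3-[4-(benzyloxy)benzyl]-8-[4-(benzyloxy)phenyl]-2,4,6-trioxooctanoate (racemic, not isolated) | CCOC(=O)C(=O)C(Cc1ccc(OCc2ccccc2)cc1)C(=O)CC(=O)CCc1ccc(OCc2ccccc2)cc1 | intermediate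
7 | ethyl 2,6-bis[4-(benzyloxy)benzyl]-1-hydroxy-3,5-dioxocyclohexane-1-carboxylate (diastereomer mixture, not isolated) | CCOC(=O)C1(O)C(Cc2ccc(OCc3ccccc3)cc2)C(=O)CC(=O)C1Cc1ccc(OCc2ccccc2)cc1 | intermediate
8 | ethyl 2,6-bis[4-(benzyloxy)benzyl]-3,5-dihydroxybenzoate | CCOC(=O)c1c(Cc2ccc(OCc3ccccc3)cc2)c(O)cc(O)c1Cc1ccc(OCc2ccccc2)cc1 | intermediate
9 | ethyl 3,5-bis(benzyloxy)-2,6-bis[4-(benzyloxy)benzyl]benzoate | CCOC(=O)c1c(Cc2ccc(OCc3ccccc3)cc2)c(OCc2ccccc2)cc(OCc2ccccc2)c1Cc1ccc(OCc2ccccc2)cc1 | intermediate
10 | {3,5-bis(benzyloxy)-2,6-bis[4-(benzyloxy)benzyl]phenyl}methanol | OCc1c(Cc2ccc(OCc3ccccc3)cc2)c(OCc2ccccc2)cc(OCc2ccccc2)c1Cc1ccc(OCc2ccccc2)cc1 | intermediate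
11 | 3,5-bis(benzyloxy)-2,6-bis[4-(benzyloxy)benzyl]benzaldehyde | O=Cc1c(Cc2ccc(OCc3ccccc3)cc2)c(OCc2ccccc2)cc(OCc2ccccc2)c1Cc1ccc(OCc2ccccc2)cc1 | intermediate
12 | 3-(benzyloxy)benzyl chloride | ClCc1cccc(OCc2ccccc2)c1 | starting material
13 | [3-(benzyloxy)benzyl]triphenylphosphonium chloride | [Cl-].c1ccc(cc1)[P+](Cc1cccc(OCc2ccccc2)c1)(c1ccccc1)c1ccccc1 | intermediate
14 | [3-(benzyloxy)benzylidene]triphenylphosphorane (ylide, not isolated) | C(=P(c1ccccc1)(c1ccccc1)c1ccccc1)c1cccc(OCc2ccccc2)c1 | intermediate
15 | 1,5-bis(benzyloxy)-2,4-bis[4-(benzyloxy)benzyl]-3-{2-[3-(benzyloxy)phenyl]ethenyl}benzene (E/Z mixture, geometry left open) | C(=Cc1cccc(OCc2ccccc2)c1)c1c(Cc2ccc(OCc3ccccc3)cc2)c(OCc2ccccc2)cc(OCc2ccccc2)c1Cc1ccc(OCc2ccccc2)cc1 | intermediate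
16 | shanciguol, 4,6-bis(4-hydroxybenzyl)-5-[2-(3-hydroxyphenyl)ethyl]benzene-1,3-diol (achiral) | Oc1ccc(Cc2c(O)cc(O)c(Cc3ccc(O)cc3)c2CCc2cccc(O)c2)cc1 | target

## Step count and least certain steps

Total step count: 9. Longest linear sequence: 8 steps (steps 1 to 6, 8 and 9); step 7 is a one-step branch.

Step 3 (key step). The most likely failure is that the ring closes the wrong way: a Claisen-type attack of the central carbon C4 on the ester carbonyl, or closure through oxygen. The acylation itself may also stall through proton transfer from the first adduct to unreacted dianion, or suffer a second addition to the new keto group. The fallback keeps the same two ring bonds but changes the one-carbon partner to one without an ester carbonyl. It sets out from 4. The dianion, with one further equivalent of LiN(iPr)2, is acylated with ethyl diethoxyacetate (CCOC(OCC)C(=O)OCC) to give 3-[4-(benzyloxy)benzyl]-8-[4-(benzyloxy)phenyl]-1,1-diethoxyoctane-2,4,6-trione F1. The same amine-mediated aldol aromatisation should then give 4,6-bis[4-(benzyloxy)benzyl]-5-(diethoxymethyl)benzene-1,3-diol F2. Brief treatment with dilute aqueous acid in THF at room temperature hydrolyses the acetal to 2,6-bis[4-(benzyloxy)benzyl]-3,5-dihydroxybenzaldehyde F3. Benzylation under the conditions of step 4 returns to the route at 11, so that steps 5 and 6 are not needed. The Claisen competitor is absent because the carbon attached to C1 is then an acetal carbon and not an ester carbonyl.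

Step 2. Hydrogenolysis of the aryl benzyl ethers may compete with saturation of the two enone double bonds, or a carbonyl group may be reduced further. The fallback avoids the unsaturated stage altogether. It sets out from 2, which is converted into its dianion (NaH, then n-BuLi, THF, 0 °C) and alkylated at a methyl terminus with 4-(benzyloxy)benzyl chloride (ClCc1ccc(OCc2ccccc2)cc1) to give 6-[4-(benzyloxy)phenyl]hexane-2,4-dione F4. A second dianion formation (LiN(iPr)2, 2 equiv, THF, −78 → 0 °C), in which the remaining methyl group should be deprotonated in preference to the methylene, and a second alkylation with the same chloride return to the route at 4. The step count is unchanged.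

Step 8. Addition of the ylide to a formyl group shielded by two ortho benzyl groups may be slow, so that the ylide decomposes before it reacts. The fallback makes the bridge as an sp3–sp3 bond. It sets out from 10, which PBr3 (CH2Cl2, 0 °C) converts into 1,5-bis(benzyloxy)-2,4-bis[4-(benzyloxy)benzyl]-3-(bromomethyl)benzene F5. Compound 12 and magnesium in THF give [3-(benzyloxy)benzyl]magnesium chloride F6, which is coupled with the bromide under Li2CuCl4 catalysis (THF, −20 → 0 °C). This gives 1,5-bis(benzyloxy)-2,4-bis[4-(benzyloxy)benzyl]-3-{2-[3-(benzyloxy)phenyl]ethyl}benzene F7, and hydrogenolysis under the conditions of step 9 returns to the route at 16. The number of steps from 10 is the same; the risk taken in exchange is homocoupling through halogen–magnesium exchange, which is why this path is held in reserve.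

## Further compounds

F1 | step 3 | 3-[4-(benzyloxy)benzyl]-8-[4-(benzyloxy)phenyl]-1,1-diethoxyoctane-2,4,6-trione (racemic) | CCOC(OCC)C(=O)C(Cc1ccc(OCc2ccccc2)cc1)C(=O)CC(=O)CCc1ccc(OCc2ccccc2)cc1
F2 | step 3 | 4,6-bis[4-(benzyloxy)benzyl]-5-(diethoxymethyl)benzene-1,3-diol | CCOC(OCC)c1c(Cc2ccc(OCc3ccccc3)cc2)c(O)cc(O)c1Cc1ccc(OCc2ccccc2)cc1
F3 | step 3 | 2,6-bis[4-(benzyloxy)benzyl]-3,5-dihydroxybenzaldehyde | O=Cc1c(Cc2ccc(OCc3ccccc3)cc2)c(O)cc(O)c1Cc1ccc(OCc2ccccc2)cc1
F4 | step 2 | 6-[4-(benzyloxy)phenyl]hexane-2,4-dione | CC(=O)CC(=O)CCc1ccc(OCc2ccccc2)cc1
F5 | step 8 | 1,5-bis(benzyloxy)-2,4-bis[4-(benzyloxy)benzyl]-3-(bromomethyl)benzene | BrCc1c(Cc2ccc(OCc3ccccc3)cc2)c(OCc2ccccc2)cc(OCc2ccccc2)c1Cc1ccc(OCc2ccccc2)cc1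
F6 | step 8 | [3-(benzyloxy)benzyl]magnesium chloride | Cl[Mg]Cc1cccc(OCc2ccccc2)c1
F7 | step 8 | 1,5-bis(benzyloxy)-2,4-bis[4-(benzyloxy)benzyl]-3-{2-[3-(benzyloxy)phenyl]ethyl}benzene | C(Cc1cccc(OCc2ccccc2)c1)c1c(Cc2ccc(OCc3ccccc3)cc2)c(OCc2ccccc2)cc(OCc2ccccc2)c1Cc1ccc(OCc2ccccc2)cc1
A1 | alternative 1 | dimethyl 2-(4-methoxybenzyl)malonate | COC(=O)C(Cc1ccc(OC)cc1)C(=O)OC
A2 | alternative 1 | (E)-3-(4-methoxybenzyl)-6-(3-methoxyphenyl)hex-3-en-2-one | CC(=O)/C(Cc1ccc(OC)cc1)=C/CCc1cccc(OC)c1
A3 | alternative 1 | methyl 1,3-bis(4-methoxybenzyl)-2-[2-(3-methoxyphenyl)ethyl]-4,6-dioxocyclohexane-1-carboxylate (diastereomer mixture) | COC(=O)C1(Cc2ccc(OC)cc2)C(=O)CC(=O)C(Cc2ccc(OC)cc2)C1CCc1cccc(OC)c1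
A4 | alternative 2 | [4,6-dimethoxy-2-[2-(3-methoxyphenyl)ethyl]-1,3-phenylene]bis(methylene) dimethyl biscarbonate | COC(=O)OCc1c(OC)cc(OC)c(COC(=O)OC)c1CCc1cccc(OC)c1
A5 | alternative 2 | 4-methoxyphenylboronic acid | COc1ccc(B(O)O)cc1
A6 | alternative 2 | pentamethyl ether of the target, 1,5-dimethoxy-2,4-bis(4-methoxybenzyl)-3-[2-(3-methoxyphenyl)ethyl]benzene | COc1ccc(Cc2c(OC)cc(OC)c(Cc3ccc(OC)cc3)c2CCc2cccc(OC)c2)cc1
A7 | alternative 2 | 3,3′,5-trimethoxybibenzyl, 1,3-dimethoxy-5-[2-(3-methoxyphenyl)ethyl]benzene | COc1cccc(CCc2cc(OC)cc(OC)c2)c1
A8 | alternative 3 | 2,4-bis(4-methoxybenzyl)-3-[2-(3-methoxyphenyl)ethyl]cyclobut-2-en-1-one (racemic) | O=C1C(Cc2ccc(OC)cc2)C(CCc2cccc(OC)c2)=C1Cc1ccc(OC)cc1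
A9 | alternative 3 | ethoxyacetylene | C#COCC
A10 | alternative 3 | 5-ethoxy-2,4-bis(4-methoxybenzyl)-3-[2-(3-methoxyphenyl)ethyl]phenol | CCOc1cc(O)c(Cc2ccc(OC)cc2)c(CCc2cccc(OC)c2)c1Cc1ccc(OC)cc1
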